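**Retrosynthetic overview**
1. The last skeletal bond is C5–C(=O). The target comes from acid deprotection of the protected chalcone. That chalcone comes from a C5-lithiated 4,6-bis(methoxymethoxy)-2,3-dihydrobenzofuran and (E)-4-(methoxymethoxy)cinnamic N-methoxy-N-methylamide, which brings ring B and the E-alkene.
2. The dihydrofuran ring (O1–C2–C3–C3a–C7a) comes from the six-membered lactone ring (O1–C(=O)–CH(OTs)–CH2–C4a–C8a) of (S)-3-tosyloxy-5,7-dihydroxy-3,4-dihydrocoumarin. A MeLi-triggered ring contraction expels the lactone carbonyl carbon as the exocyclic C(CH3)2OH carbon.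
3. Enabling feature: C2 of the dihydrofuran carries O1 and, outside the ring, the oxygen-bearing carbon C(CH3)2OH. This O1–C2–C(O) array is the skeleton of an alpha-oxygenated aryl ester, so the carbinol carbon can sit inside a six-membered ring as C=O between O1 and C2. In addition, C3a lies between two equivalent oxygens (O1 and the C4 oxygen) of the phloroglucinol ring, so re-closure has no regiochemical choice.
4. The lactone comes from a 2,4,6-tris(benzyloxy)phenyl Grignard reagent and methyl (S)-glycidate (the only source of chirality), followed by tosylation, hydrogenolysis and lactonisation.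
5. Ring order: both benzene rings are bought; the lactone ring forms in step 4; a transient oxirane and then the dihydrofuran form in step 5.

Key step: step 5

Remark: the stereocentre of the target is read as (S). Metal-bearing intermediates are drawn with covalent O–Li, C–Li and C–Mg bonds. Compound 19 forms as a mixture of epimers at its hemiaminal carbon, which is lost again in the same step.

**Step 1**
Reactants: 1 1,3,5-tris(benzyloxy)benzene
Product: 2 2-bromo-1,3,5-tris(benzyloxy)benzene
Conditions: NBS (1.0 equiv), CH2Cl2, −20 → 0 °C, dark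
Reagents that add atoms: N-bromosuccinimide, O=C1CCC(=O)N1Br
Why: Electrophilic aromatic bromination; the three free positions of this strongly activated arene are equivalent, so one equivalent of NBS at low temperature should stop at the monobromide.

**Step 2**
Reactants: 2 2-bromo-1,3,5-tris(benzyloxy)benzene; 3 methyl (S)-glycidate
Product: 5 methyl (S)-2-hydroxy-3-[2,4,6-tris(benzyloxy)phenyl]propanoate, via arylmagnesium bromide 4 (not isolated)
Conditions: Mg, LiCl, THF, 25 °C; CuBr·SMe2 (15 mol%), −40 °C; then 3, −40 → −10 °C; aqueous work-up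
Reagents that add atoms: none
Why: Copper-catalysed SN2 opening of a terminal epoxide by an aryl Grignard reagent; attack goes to the unhindered CH2, the di-ortho-substituted aryl group is too hindered to attack the ester, and the C–O bond at the stereocentre is untouched, so the (S) configuration of 3 is carried into 5.

**Step 3**
Reactants: 5 methyl (S)-2-hydroxy-3-[2,4,6-tris(benzyloxy)phenyl]propanoate
Product: 6 methyl (S)-2-(tosyloxy)-3-[2,4,6-tris(benzyloxy)phenyl]propanoate
Conditions: TsCl, Et3N, DMAP (cat.), CH2Cl2, 0 °C → rt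
Reagents that add atoms: p-toluenesulfonyl chloride, Cc1ccc(cc1)S(=O)(=O)Cl
Why: O-sulfonylation of a secondary alcohol with retention (the C–O bond is not touched); tosylate is preferred to mesylate because it has no acidic S–CH3 protons that could interfere in step 5.

**Step 4**
Reactants: 6 methyl (S)-2-(tosyloxy)-3-[2,4,6-tris(benzyloxy)phenyl]propanoate
Product: 8 (S)-5,7-dihydroxy-2-oxochroman-3-yl 4-methylbenzenesulfonate, via triol ester 7 (not isolated)
Conditions: H2 (1 atm), Pd/C, EtOAc, rt; filter; then camphorsulfonic acid (cat.), MeCN/PhMe, 4 Å MS, 50 °C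
Reagents that add atoms: none
Why: Hydrogenolysis of the benzyl aryl ethers, then acid-catalysed lactonisation (6-exo-trig transesterification) onto either of the two equivalent ortho phenols; the alkyl tosylate and the stereocentre are inert to both operations, and no base touches the acidic alpha-position.

**Step 5**
Reactants: 8 (S)-5,7-dihydroxy-2-oxochroman-3-yl 4-methylbenzenesulfonate
Product: 12 (S)-2-(2-hydroxypropan-2-yl)-2,3-dihydrobenzofuran-4,6-diol, via tosyloxy ketone 9 (not isolated), via tosyloxy carbinol 10 (not isolated), via oxirane 11 (not isolated)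
Conditions: MeLi·LiBr (4.4 equiv), THF, −78 °C, 8 added slowly to the reagent; then DMPU, −78 → 23 → 45 °C, argon; pH 6 buffer
Reagents that add atoms: methyllithium, [Li]C
Why: Proposed new method: after deprotonation of both phenols, MeLi adds twice to the activated aryl-ester carbonyl of 8 (ring fission to ketone 9, then carbinol 10), which turns the ring carbonyl carbon into the exocyclic C(CH3)2O–Li and frees the former ring oxygen as a phenoxide; on warming the tertiary alkoxide displaces the vicinal tosylate (3-exo-tet) to oxirane 11 and an ortho phenoxide opens 11 at its secondary carbon (5-exo-tet), so a six-membered ring is exchanged for the five-membered one with two new C–C bonds in the same flask. The closest known reaction types are the Perkin coumarin-to-benzofuran ring contraction (lactone fission followed by O-alkylative re-closure), the conversion of alpha-sulfonyloxy or alpha-halo esters into trisubstituted oxiranes by two equivalents of an organometallic reagent, and the base-induced 5-exo cyclisation of ortho-(3,3-dimethyloxiranylmethyl)phenols; new is only their merger on a 3-sulfonyloxy-3,4-dihydrocoumarin. No stereocentre is created: C3 of 8, set by glycidate 3, undergoes two SN2 inversions (alkoxide, then phenoxide), so (S)-8 should give (S)-12. Chemoselectivity for addition over enolisation is secured by the high electrophilicity of the aryl ester and of alpha-tosyloxy ketone 9, by −78 °C and by adding 8 to excess MeLi. The oxirane pathway must beat direct displacement of tosylate by phenoxide (which would give the enantiomer): the quaternary carbinol carbon next to C–OTs retards that neopentyl-type SN2, while its gem-dimethyl group accelerates the 3-exo closure by the far more basic alkoxide. 5-exo is preferred to 6-endo because under basic, non-ionising conditions the phenoxide attacks the less substituted oxirane carbon, and there is no choice of oxygen because both ortho phenoxides of the 2,4,6-trioxygenated ring are equivalent.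

**Step 6**
Reactants: 12 (S)-2-(2-hydroxypropan-2-yl)-2,3-dihydrobenzofuran-4,6-diol
Product: 13 (S)-2-[4,6-bis(methoxymethoxy)-2,3-dihydrobenzofuran-2-yl]propan-2-ol
Conditions: MOMCl (2.4 equiv), i-Pr2NEt, CH2Cl2, 0 °C → rt
Reagents that add atoms: chloromethyl methyl ether, COCCl
Why: Phenol-selective acetal protection (O-alkylation); the acidic phenols react under amine base, while the hindered tertiary alcohol should stay free.

**Step 7**
Reactants: 13 (S)-2-[4,6-bis(methoxymethoxy)-2,3-dihydrobenzofuran-2-yl]propan-2-ol
Product: 14 (S)-triethyl{2-[4,6-bis(methoxymethoxy)-2,3-dihydrobenzofuran-2-yl]propan-2-yloxy}silane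
Conditions: TESOTf, 2,6-lutidine, CH2Cl2, −78 → 0 °C
Reagents that add atoms: triethylsilyl trifluoromethanesulfonate, CC[Si](CC)(CC)OS(=O)(=O)C(F)(F)F
Why: Silylation of a tertiary alcohol with a silyl triflate; the bulky, non-coordinating silyl ether avoids a lithium alkoxide chelated to O1 that could steer the metalation of step 10 to C7.

**Step 8**
Reactants: 15 4-hydroxybenzaldehyde
Product: 16 4-(methoxymethoxy)benzaldehyde
Conditions: MOMCl, i-Pr2NEt, CH2Cl2, 0 °C → rt
Reagents that add atoms: chloromethyl methyl ether, COCCl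
Why: Standard O-alkylation of a phenol to its methoxymethyl ether, giving the same acid-labile group as on ring A.

**Step 9**
Reactants: 16 4-(methoxymethoxy)benzaldehyde
Product: 17 (E)-N-methoxy-N-methyl-3-[4-(methoxymethoxy)phenyl]acrylamide
Conditions: (EtO)2P(O)CH2C(O)N(OMe)Me, NaH, THF, 0 °C → rt
Reagents that add atoms: diethyl [2-(methoxy(methyl)amino)-2-oxoethyl]phosphonate, CCOP(=O)(CC(=O)N(C)OC)OCC
Why: Horner–Wadsworth–Emmons olefination; a stabilised phosphonate anion and an aromatic aldehyde should give the E-alkene under thermodynamic control of the oxaphosphetane pathway.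

**Step 10**
Reactants: 14 (S)-triethyl{2-[4,6-bis(methoxymethoxy)-2,3-dihydrobenzofuran-2-yl]propan-2-yloxy}silane; 17 (E)-N-methoxy-N-methyl-3-[4-(methoxymethoxy)phenyl]acrylamide
Product: 20 (E)-1-[(2S)-4,6-bis(methoxymethoxy)-2-(2-triethylsilyloxypropan-2-yl)-2,3-dihydrobenzofuran-5-yl]-3-[4-(methoxymethoxy)phenyl]prop-2-en-1-one, via aryllithium 18 (not isolated), via lithium hemiaminal 19 (not isolated)
Conditions: n-BuLi (1.15 equiv), THF, 0 °C; then 17, −78 → 0 °C; aqueous work-up
Reagents that add atoms: none
Why: Directed ortho-metalation followed by Weinreb ketone synthesis; C5–H is the only position flanked by two chelating OMOM groups, the hard aryllithium attacks the amide carbonyl (1,2), and the chelated adduct 19 holds until work-up, so neither over-addition nor loss of the E-alkene is expected.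

**Step 11**
Reactants: 20 (E)-1-[(2S)-4,6-bis(methoxymethoxy)-2-(2-triethylsilyloxypropan-2-yl)-2,3-dihydrobenzofuran-5-yl]-3-[4-(methoxymethoxy)phenyl]prop-2-en-1-one
Product: 21 (E)-1-[(2S)-4,6-dihydroxy-2-(2-hydroxypropan-2-yl)-2,3-dihydrobenzofuran-5-yl]-3-(4-hydroxyphenyl)prop-2-en-1-one
Conditions: 3 M aq. HCl/MeOH, rt; extractive work-up kept at pH 4–5, no base
Reagents that add atoms: none
Why: Acid-catalysed acetal exchange of the three aryl MOM ethers and solvolysis of the TES ether; room temperature and an acidic medium should keep the chalcone open, and the tertiary alcohol (beta to O1, a poor cation precursor) and C2 are not affected.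

**Compound list**
1 | 1,3,5-tris(benzyloxy)benzene | C(Oc1cc(OCc2ccccc2)cc(OCc2ccccc2)c1)c1ccccc1 | starting material
2 | 2-bromo-1,3,5-tris(benzyloxy)benzene | Brc1c(OCc2ccccc2)cc(OCc2ccccc2)cc1OCc1ccccc1 | intermediate
3 | methyl (S)-glycidate | COC(=O)[C@@H]1CO1 | starting material
4 | 2,4,6-tris(benzyloxy)phenylmagnesium bromide | Br[Mg]c1c(OCc2ccccc2)cc(OCc2ccccc2)cc1OCc1ccccc1 | intermediate
5 | methyl (S)-2-hydroxy-3-[2,4,6-tris(benzyloxy)phenyl]propanoate | COC(=O)[C@@H](O)Cc1c(OCc2ccccc2)cc(OCc2ccccc2)cc1OCc1ccccc1 | intermediate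
6 | methyl (S)-2-(tosyloxy)-3-[2,4,6-tris(benzyloxy)phenyl]propanoate | COC(=O)[C@@H](OS(=O)(=O)c1ccc(C)cc1)Cc1c(OCc2ccccc2)cc(OCc2ccccc2)cc1OCc1ccccc1 | intermediate
7 | methyl (S)-2-(tosyloxy)-3-(2,4,6-trihydroxyphenyl)propanoate | COC(=O)[C@@H](OS(=O)(=O)c1ccc(C)cc1)Cc1c(O)cc(O)cc1O | intermediate
8 | (S)-5,7-dihydroxy-2-oxochroman-3-yl 4-methylbenzenesulfonate | O=C1Oc2cc(O)cc(O)c2C[C@@H]1OS(=O)(=O)c1ccc(C)cc1 | intermediate
9 | (S)-3-oxo-1-(2,4,6-trihydroxyphenyl)butan-2-yl tosylate, trilithium phenoxide | CC(=O)[C@@H](OS(=O)(=O)c1ccc(C)cc1)Cc1c(O[Li])cc(O[Li])cc1O[Li] | intermediate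
10 | (S)-3-hydroxy-3-methyl-1-(2,4,6-trihydroxyphenyl)butan-2-yl tosylate, tetralithium salt | CC(C)(O[Li])[C@@H](OS(=O)(=O)c1ccc(C)cc1)Cc1c(O[Li])cc(O[Li])cc1O[Li] | intermediate
11 | 2-{[(R)-3,3-dimethyloxiran-2-yl]methyl}benzene-1,3,5-triol, trilithium salt | CC1(C)O[C@@H]1Cc1c(O[Li])cc(O[Li])cc1O[Li] | intermediate
12 | (S)-2-(2-hydroxypropan-2-yl)-2,3-dihydrobenzofuran-4,6-diol | CC(C)(O)[C@@H]1Cc2c(cc(O)cc2O)O1 | intermediate
13 | (S)-2-[4,6-bis(methoxymethoxy)-2,3-dihydrobenzofuran-2-yl]propan-2-ol | CC(C)(O)[C@@H]1Cc2c(cc(OCOC)cc2OCOC)O1 | intermediate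
14 | (S)-triethyl{2-[4,6-bis(methoxymethoxy)-2,3-dihydrobenzofuran-2-yl]propan-2-yloxy}silane | CC(C)(O[Si](CC)(CC)CC)[C@@H]1Cc2c(cc(OCOC)cc2OCOC)O1 | intermediate
15 | 4-hydroxybenzaldehyde | O=Cc1ccc(O)cc1 | starting material
16 | 4-(methoxymethoxy)benzaldehyde | O=Cc1ccc(OCOC)cc1 | intermediate
17 | (E)-N-methoxy-N-methyl-3-[4-(methoxymethoxy)phenyl]acrylamide | CON(C)C(=O)/C=C/c1ccc(OCOC)cc1 | intermediate
18 | C5-lithiated 14 | CC(C)(O[Si](CC)(CC)CC)[C@@H]1Cc2c(cc(OCOC)c([Li])c2OCOC)O1 | intermediate
19 | lithium hemiaminal from 18 and 17 (epimers at the hemiaminal carbon) | CC(C)(O[Si](CC)(CC)CC)[C@@H]1Cc2c(cc(OCOC)c(C(O[Li])(N(C)OC)/C=C/c3ccc(OCOC)cc3)c2OCOC)O1 | intermediate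
20 | (E)-1-[(2S)-4,6-bis(methoxymethoxy)-2-(2-triethylsilyloxypropan-2-yl)-2,3-dihydrobenzofuran-5-yl]-3-[4-(methoxymethoxy)phenyl]prop-2-en-1-one | CC(C)(O[Si](CC)(CC)CC)[C@@H]1Cc2c(cc(OCOC)c(C(=O)/C=C/c3ccc(OCOC)cc3)c2OCOC)O1 | intermediate
21 | (E)-1-[(2S)-4,6-dihydroxy-2-(2-hydroxypropan-2-yl)-2,3-dihydrobenzofuran-5-yl]-3-(4-hydroxyphenyl)prop-2-en-1-one | CC(C)(O)[C@@H]1Cc2c(cc(O)c(C(=O)/C=C/c3ccc(O)cc3)c2O)O1 | target

Total step count: 11. Longest linear sequence: 9 (steps 1–7, 10, 11); steps 8 and 9 form the side branch.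

**Steps most likely to fail**

Step 5.
- **What may go wrong:**
  - Enolisation of the lactone or of ketone 9 by MeLi, with loss of configurational purity.
  - Displacement of tosylate by phenoxide before the oxirane has formed, which erodes the enantiomeric purity.
  - Attack of MeLi at sulfur.
  - Oxirane opening at the tertiary carbon.
- **Fallback:** it uses known chemistry and is still a six-to-five contraction, but methoxide breaks the lactone and the methyl groups are added afterwards.
  - It sets out from 8. LiCl (one equivalent) in DMF replaces tosylate by chloride with inversion and gives (R)-3-chloro-5,7-dihydroxychroman-2-one F1.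
  - K2CO3 in MeOH at 0 °C cleaves the aryl ester, and the freed phenoxide displaces chloride in an intramolecular Williamson etherification. This closure is 5-exo-tet with a second inversion and is the saturated counterpart of the Perkin rearrangement. It gives methyl (S)-4,6-dihydroxy-2,3-dihydrobenzofuran-2-carboxylate F2.
  - Excess MeMgBr in THF converts the ester into the carbinol, and the route is rejoined at 12.

Step 10.
- **What may go wrong:** metalation beside the ring oxygen (C7) competing with C5, or base-induced beta-elimination that opens the dihydrofuran.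
- **Fallback:** it uses a blocking group placed by electrophilic substitution, which prefers the less hindered position ortho to the ring oxygen.
  - It sets out from 14. NBS in MeCN at 0 °C gives the 7-bromo derivative of 14 F3.
  - Bromine–lithium exchange (n-BuLi, −78 °C) and TMSCl give the 7-trimethylsilyl derivative of 14 F4, in which C5–H is the only aromatic hydrogen left.
  - Metalation and acylation with 17 as in step 10 give the 7-trimethylsilyl derivative of 20 F5.
  - The acid treatment of step 11 removes the MOM and TES groups and, by ipso-protonation of the electron-rich ring, the aryl silane. The route is rejoined at 21.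

Step 11.
- **What may go wrong:** acid-catalysed oxa-Michael closure of the C4 or C6 hydroxyl onto the enone (chalcone-to-flavanone isomerisation) during or after loss of the MOM groups.
- **Fallback:** it deprotects before the enone exists.
  - It sets out from 14. Lithiation as in step 10 and N-methoxy-N-methylacetamide give the protected 5-acetyl compound F6.
  - 3 M HCl/MeOH gives 1-[(2S)-4,6-dihydroxy-2-(2-hydroxypropan-2-yl)-2,3-dihydrobenzofuran-5-yl]ethanone F7, which cannot cyclise.
  - Claisen–Schmidt condensation of F7 with 15 in concentrated KOH/EtOH–H2O keeps the product as the open polyphenoxide. Cold acidification then sets the chalcone free, and the route is rejoined at 21.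

**Further compounds**
F1 | step 5 | (R)-3-chloro-5,7-dihydroxychroman-2-one | O=C1Oc2cc(O)cc(O)c2C[C@H]1Cl
F2 | step 5 | methyl (S)-4,6-dihydroxy-2,3-dihydrobenzofuran-2-carboxylate | COC(=O)[C@@H]1Cc2c(cc(O)cc2O)O1
F3 | step 10 | (S)-{2-[7-bromo-4,6-bis(methoxymethoxy)-2,3-dihydrobenzofuran-2-yl]propan-2-yloxy}triethylsilane | CC(C)(O[Si](CC)(CC)CC)[C@@H]1Cc2c(c(Br)c(OCOC)cc2OCOC)O1
F4 | step 10 | (S)-triethyl{2-[4,6-bis(methoxymethoxy)-7-(trimethylsilyl)-2,3-dihydrobenzofuran-2-yl]propan-2-yloxy}silane | CC(C)(O[Si](CC)(CC)CC)[C@@H]1Cc2c(c([Si](C)(C)C)c(OCOC)cc2OCOC)O1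
F5 | step 10 | (E)-1-[(2S)-4,6-bis(methoxymethoxy)-2-(2-triethylsilyloxypropan-2-yl)-7-(trimethylsilyl)-2,3-dihydrobenzofuran-5-yl]-3-[4-(methoxymethoxy)phenyl]prop-2-en-1-one | CC(C)(O[Si](CC)(CC)CC)[C@@H]1Cc2c(c([Si](C)(C)C)c(OCOC)c(C(=O)/C=C/c3ccc(OCOC)cc3)c2OCOC)O1
F6 | step 11 | 1-[(2S)-4,6-bis(methoxymethoxy)-2-(2-triethylsilyloxypropan-2-yl)-2,3-dihydrobenzofuran-5-yl]ethanone | CC(C)(O[Si](CC)(CC)CC)[C@@H]1Cc2c(cc(OCOC)c(C(C)=O)c2OCOC)O1
F7 | step 11 | 1-[(2S)-4,6-dihydroxy-2-(2-hydroxypropan-2-yl)-2,3-dihydrobenzofuran-5-yl]ethanone | CC(C)(O)[C@@H]1Cc2c(cc(O)c(C(C)=O)c2O)O1
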